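**Retrosynthetic overview**

1. Labels: rings A to E are counted from the phloroglucinol end and the carbons of each ring are numbered 1 to 6. The four ether oxygens join ring A carbon 1 to ring B carbon 1, ring B carbon 5 to ring C carbon 1, ring C carbon 6 to ring D carbon 1, and ring D carbon 4 to ring E carbon 1.
2. The target comes from its fully O-alkylated form by cleavage of thirteen alkyl ethers. The ether between ring B carbon 5 and ring C carbon 1 is then cut into an AB phenol (free hydroxyl on ring B carbon 5) and a CDE aryl bromide (bromine on ring C carbon 1), joined by a CuI-catalysed Ullmann coupling.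
3. The strategy rests on ring B: it carries the ring A oxygen on carbon 1 between the two CH positions (carbons 2 and 6), the ring C oxygen on carbon 5 meta to it, and oxygens on carbons 3, 4 and 5 in a row. A cyclobutenone–ynol ether benzannulation writes exactly this pattern, so ring B is built de novo (new bonds between its carbons 5 and 6 and between its carbons 1 and 2) from 3-ethoxy-4-methoxycyclobutenone and the ethynyl ether of 2,4,6-trimethoxyphenol. The hindered ether between rings A and B comes in ready-made with the alkyne.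
4. The CDE bromide is made by two oxidative copper couplings of arylboronic acids (first the ether from ring D carbon 4 to ring E carbon 1, then the ether from ring C carbon 6 to ring D carbon 1). Each time the doubly flanked oxygen is the phenol partner and an aryl bromide is a spectator.
5. Ring order: rings A, C, D and E are bought as arenes; ring B is the only ring formed (step 4).

Key step: step 4

Remark: the target has no stereocentre, so the cyclobutenone is used as the racemate; its one stereocentre becomes aromatic carbon 4 of ring B.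

**Route**

Step 1
Reactants: 1 2,4,6-trimethoxyphenol; 2 trichloroethylene
Product: 4 (E)-2-[(1,2-dichloroethenyl)oxy]-1,3,5-trimethoxybenzene, via dichloroacetylene 3 (not isolated)
Conditions: K2CO3, DMF, 70 °C, Ar
Reagents that add atoms: none
Why: Base-induced loss of HCl from trichloroethylene gives dichloroacetylene in the flask, to which the phenoxide adds in anti fashion (the standard dichlorovinyl ether synthesis from phenols), so the hindered oxygen on ring A carbon 1 reacts as a nucleophile at an sp carbon, where its two ortho methoxy groups do not interfere.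

Step 2
Reactants: 4 (E)-2-[(1,2-dichloroethenyl)oxy]-1,3,5-trimethoxybenzene
Product: 7 2-(ethynyloxy)-1,3,5-trimethoxybenzene, via chloroethynyl ether 5 (not isolated), via lithium acetylide 6 (not isolated)
Conditions: n-BuLi (2.3 equiv), THF, −78 → −40 °C; H2O, −78 °C; used at once
Reagents that add atoms: none
Why: Deprotonation of the vinylic CH and β-elimination of LiCl give the chloroalkyne, chlorine–lithium exchange with the second equivalent of n-BuLi gives the acetylide, and protonation gives the terminal aryl ynol ether (the usual ynol ether synthesis from dichlorovinyl ethers).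

Step 3
Reactants: 8 methoxyacetyl chloride; 9 ethoxyacetylene
Product: 11 racemic 3-ethoxy-4-methoxycyclobut-2-en-1-one, via methoxyketene 10 (not isolated)
Conditions: Et3N, 9 (3 equiv), Et2O, slow addition of 8, 0 °C → rt
Reagents that add atoms: none
Why: Dehydrochlorination gives methoxyketene, which undergoes the thermal ketene–ynol ether (2+2) cycloaddition with its carbonyl carbon bonding to the CH terminus of ethoxyacetylene, so ethoxy sits on ring carbon 3 and methoxy on ring carbon 4; the stereocentre at carbon 4 forms as a racemate and is lost in step 4.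

Step 4
Reactants: 11 racemic 3-ethoxy-4-methoxycyclobut-2-en-1-one; 7 2-(ethynyloxy)-1,3,5-trimethoxybenzene
Product: 16 3-ethoxy-2-methoxy-5-(2,4,6-trimethoxyphenoxy)phenol, via vinylketene 12 (not isolated), via vinylcyclobutenone 13 (not isolated), via dienylketene 14 (not isolated), via cyclohexadienone 15 (not isolated)
Conditions: 7 (1.5 equiv), toluene, 110 °C, sealed tube, Ar
Reagents that add atoms: none
Why: Heating opens 11 by 4π electrocyclic cleavage of the bond between its carbonyl carbon and carbon 4 (methoxy rotating outward) to vinylketene 12, which adds (2+2) across the triple bond of 7 to give cyclobutenone 13; a second 4π opening gives dienylketene 14, whose 6π electrocyclisation and tautomerisation (via dienone 15) should give phenol 16. The closest known reaction type is the Danheiser benzannulation of cyclobutenones with alkoxy- and siloxyacetylenes, which gives resorcinol monoethers with the alkyne oxygen meta to the new hydroxyl; here it is applied to a 3,4-dialkoxycyclobutenone and an aryl ethynyl ether. Ring B, a six-membered carbocycle, is closed by the 6π electrocyclisation of 14 (bond between ring B carbons 4 and 5), after the (2+2) step has made the new skeletal bonds between ring B carbons 5 and 6 and between ring B carbons 1 and 2. No stereocentre is formed; the stereocentre at carbon 4 of racemic 11 ends as aromatic carbon 4 of ring B. The step needs one regiochemistry in the ketene–alkyne addition, ketene carbonyl carbon to the CH terminus of the ynol ether, and the polarisation of the two partners secures it (the alkyne is nucleophilic at the carbon remote from oxygen, all the more because the two ortho methoxy groups twist ring A out of conjugation with the ether oxygen), so the aryloxy group ends on ring B carbon 1 between the CH groups at carbons 2 and 6. The ynol ether of a phenol has no hydrogen β to oxygen, so the retro-ene loss of ketene that limits alkyl ynol ethers at this temperature is closed, and the unproductive rotamer of the second ring opening returns to 13 because that opening is reversible.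

Step 5
Reactants: 17 4-bromo-2,6-dimethoxyphenol; 18 (3,4,5-trimethoxyphenyl)boronic acid
Product: 19 5-bromo-1,3-dimethoxy-2-(3,4,5-trimethoxyphenoxy)benzene
Conditions: Cu(OAc)2 (20 mol %), pyridine, 4 Å MS, O2 (1 atm), CH2Cl2, rt; 18 (2 equiv)
Reagents that add atoms: none
Why: Chan–Lam–Evans oxidative O-arylation, in which the doubly flanked oxygen on ring D carbon 4 is the phenol and the unhindered carbon 1 of ring E comes from the boronic acid, and which at room temperature leaves the aryl bromide untouched.

Step 6
Reactants: 19 5-bromo-1,3-dimethoxy-2-(3,4,5-trimethoxyphenoxy)benzene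
Product: 22 [3,5-dimethoxy-4-(3,4,5-trimethoxyphenoxy)phenyl]boronic acid, via aryllithium 20 (not isolated), via lithium borate 21 (not isolated)
Conditions: B(OiPr)3, THF–toluene, −78 °C, then n-BuLi dropwise (in situ quench); 1 M HCl, 0 °C
Reagents that add atoms: triisopropyl borate CC(C)OB(OC(C)C)OC(C)C; water O
Why: Bromine–lithium exchange at ring D carbon 1 is faster than attack of n-BuLi on the borate at −78 °C, so the aryllithium is trapped as the ate complex as it forms, before lithium can move next to a methoxy group, and acid hydrolysis gives the boronic acid (lithiation–borylation).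

Step 7
Reactants: 23 2,3,4-trimethoxyphenol
Product: 24 6-bromo-2,3,4-trimethoxyphenol
Conditions: NBS (1.0 equiv), i-Pr2NH (10 mol %), CH2Cl2, 0 °C
Reagents that add atoms: N-bromosuccinimide O=C1CCC(=O)N1Br
Why: Amine-catalysed ortho-bromination of a phenol (electrophilic aromatic substitution by the N-bromoamine held on the hydroxyl by a hydrogen bond) is directed to the only free ortho position, which is also para to the 3-methoxy group and becomes carbon 1 of ring C.

Step 8
Reactants: 24 6-bromo-2,3,4-trimethoxyphenol; 22 [3,5-dimethoxy-4-(3,4,5-trimethoxyphenoxy)phenyl]boronic acid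
Product: 25 1-bromo-2-[3,5-dimethoxy-4-(3,4,5-trimethoxyphenoxy)phenoxy]-3,4,5-trimethoxybenzene
Conditions: Cu(OAc)2 (20 mol %), pyridine, 4 Å MS, O2 (1 atm), CH2Cl2, rt; 22 (2 equiv)
Reagents that add atoms: none
Why: Chan–Lam–Evans O-arylation tolerates phenols with both ortho positions substituted, an ortho halogen included, and takes the unhindered carbon 1 of ring D from boron, while the bromide on ring C carbon 1 is inert to the room-temperature divalent-copper conditions and is kept for step 9.

Step 9
Reactants: 16 3-ethoxy-2-methoxy-5-(2,4,6-trimethoxyphenoxy)phenol; 25 1-bromo-2-[3,5-dimethoxy-4-(3,4,5-trimethoxyphenoxy)phenoxy]-3,4,5-trimethoxybenzene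
Product: 26 2-[3,5-dimethoxy-4-(3,4,5-trimethoxyphenoxy)phenoxy]-1-[3-ethoxy-2-methoxy-5-(2,4,6-trimethoxyphenoxy)phenoxy]-3,4,5-trimethoxybenzene
Conditions: CuI (20 mol %), picolinic acid (40 mol %), K3PO4 (2 equiv), DMSO, 100 °C, Ar
Reagents that add atoms: none
Why: Ligand-accelerated Ullmann diaryl ether synthesis with the CuI–picolinic acid system suits electron-rich partners that each carry one ortho substituent (the methoxy on ring B carbon 4 next to the hydroxyl on carbon 5, the aryloxy on ring C carbon 6 next to the bromide on carbon 1), and no other halide or free hydroxyl is present.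

Step 10
Reactants: 26 2-[3,5-dimethoxy-4-(3,4,5-trimethoxyphenoxy)phenoxy]-1-[3-ethoxy-2-methoxy-5-(2,4,6-trimethoxyphenoxy)phenoxy]-3,4,5-trimethoxybenzene
Product: 27 2-(3-{2-[3,5-dihydroxy-4-(3,4,5-trihydroxyphenoxy)phenoxy]-3,4,5-trihydroxyphenoxy}-4,5-dihydroxyphenoxy)benzene-1,3,5-triol (CNP0228612.0)
Conditions: BBr3 (30 equiv), CH2Cl2, −78 °C → rt, Ar; degassed H2O, 0 °C; Sephadex LH-20
Reagents that add atoms: none
Why: Lewis acid-mediated dealkylation of aryl alkyl ethers (boron binds each alkoxy oxygen and bromide removes methyl or ethyl by SN2) leaves the four diaryl ether bonds intact, since an sp2 carbon is not displaced, and should give the thirteen free hydroxyls after hydrolysis of the B–O bonds.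

**Compound list**

1 | 2,4,6-trimethoxyphenol | COc1cc(OC)c(O)c(OC)c1 | starting material
2 | trichloroethylene | ClC=C(Cl)Cl | starting material
3 | dichloroacetylene | ClC#CCl | intermediate (not isolated)
4 | (E)-2-[(1,2-dichloroethenyl)oxy]-1,3,5-trimethoxybenzene | Cl/C=C(/Cl)Oc1c(OC)cc(OC)cc1OC | intermediate
5 | 2-[(chloroethynyl)oxy]-1,3,5-trimethoxybenzene | ClC#COc1c(OC)cc(OC)cc1OC | intermediate (not isolated)
6 | [(2,4,6-trimethoxyphenoxy)ethynyl]lithium | [Li]C#COc1c(OC)cc(OC)cc1OC | intermediate (not isolated)
7 | 2-(ethynyloxy)-1,3,5-trimethoxybenzene | C#COc1c(OC)cc(OC)cc1OC | intermediate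
8 | methoxyacetyl chloride | COCC(=O)Cl | starting material
9 | ethoxyacetylene | CCOC#C | starting material
10 | methoxyketene | COC=C=O | intermediate (not isolated)
11 | racemic 3-ethoxy-4-methoxycyclobut-2-en-1-one | CCOC1=CC(=O)C1OC | intermediate
12 | (Z)-3-ethoxy-4-methoxybuta-1,3-dien-1-one | O=C=C/C(OCC)=C/OC | intermediate (not isolated)
13 | racemic 4-[(Z)-1-ethoxy-2-methoxyethenyl]-3-(2,4,6-trimethoxyphenoxy)cyclobut-2-en-1-one | O=C1C=C(Oc2c(OC)cc(OC)cc2OC)C1/C(OCC)=C/OC | intermediate (not isolated)
14 | (3E,5Z)-5-ethoxy-6-methoxy-3-(2,4,6-trimethoxyphenoxy)hexa-1,3,5-trien-1-one | O=C=C/C(Oc1c(OC)cc(OC)cc1OC)=C\C(OCC)=C\OC | intermediate (not isolated)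
15 | racemic 5-ethoxy-6-methoxy-3-(2,4,6-trimethoxyphenoxy)cyclohexa-2,4-dien-1-one | O=C1C=C(Oc2c(OC)cc(OC)cc2OC)C=C(OCC)C1OC | intermediate (not isolated)
16 | 3-ethoxy-2-methoxy-5-(2,4,6-trimethoxyphenoxy)phenol | CCOc1cc(Oc2c(OC)cc(OC)cc2OC)cc(O)c1OC | intermediate
17 | 4-bromo-2,6-dimethoxyphenol | COc1cc(Br)cc(OC)c1O | starting material
18 | (3,4,5-trimethoxyphenyl)boronic acid | COc1cc(B(O)O)cc(OC)c1OC | starting material
19 | 5-bromo-1,3-dimethoxy-2-(3,4,5-trimethoxyphenoxy)benzene | COc1cc(Br)cc(OC)c1Oc1cc(OC)c(OC)c(OC)c1 | intermediate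
20 | [3,5-dimethoxy-4-(3,4,5-trimethoxyphenoxy)phenyl]lithium | [Li]c1cc(OC)c(Oc2cc(OC)c(OC)c(OC)c2)c(OC)c1 | intermediate (not isolated)
21 | lithium [3,5-dimethoxy-4-(3,4,5-trimethoxyphenoxy)phenyl]tri(propan-2-yloxy)borate | [Li+].CC(C)O[B-](OC(C)C)(OC(C)C)c1cc(OC)c(Oc2cc(OC)c(OC)c(OC)c2)c(OC)c1 | intermediate (not isolated)
22 | [3,5-dimethoxy-4-(3,4,5-trimethoxyphenoxy)phenyl]boronic acid | OB(O)c1cc(OC)c(Oc2cc(OC)c(OC)c(OC)c2)c(OC)c1 | intermediate
23 | 2,3,4-trimethoxyphenol | COc1ccc(O)c(OC)c1OC | starting material
24 | 6-bromo-2,3,4-trimethoxyphenol | COc1cc(Br)c(O)c(OC)c1OC | intermediate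
25 | 1-bromo-2-[3,5-dimethoxy-4-(3,4,5-trimethoxyphenoxy)phenoxy]-3,4,5-trimethoxybenzene | COc1cc(Br)c(Oc2cc(OC)c(Oc3cc(OC)c(OC)c(OC)c3)c(OC)c2)c(OC)c1OC | intermediate
26 | 2-[3,5-dimethoxy-4-(3,4,5-trimethoxyphenoxy)phenoxy]-1-[3-ethoxy-2-methoxy-5-(2,4,6-trimethoxyphenoxy)phenoxy]-3,4,5-trimethoxybenzene | CCOc1cc(Oc2c(OC)cc(OC)cc2OC)cc(Oc2cc(OC)c(OC)c(OC)c2Oc2cc(OC)c(Oc3cc(OC)c(OC)c(OC)c3)c(OC)c2)c1OC | intermediate
27 | 2-(3-{2-[3,5-dihydroxy-4-(3,4,5-trihydroxyphenoxy)phenoxy]-3,4,5-trihydroxyphenoxy}-4,5-dihydroxyphenoxy)benzene-1,3,5-triol | Oc1cc(O)c(Oc2cc(O)c(O)c(Oc3cc(O)c(O)c(O)c3Oc3cc(O)c(Oc4cc(O)c(O)c(O)c4)c(O)c3)c2)c(O)c1 | target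

**Step count and risks**

Total step count: 10. Longest linear sequence: 5 steps (1, 2, 4, 9, 10; the CDE branch 5, 6, 8, 9, 10 is equally long).

Steps most likely to fail:

1. Step 4. The ring opening of the vinylogous-ester cyclobutenone may be too slow at a temperature the aryl ynol ether survives. The aryloxyalkyne may also trap the vinylketene too slowly, so that ketene dimerisation and acylation of the product phenol by the ketene take over. Fallback, setting out from 1 and coming back at 16: ring B is taken from a ready-made arene. Purchased 5-bromo-3-ethoxy-2-hydroxybenzaldehyde F1 is O-methylated (MeI, K2CO3, DMF) to 5-bromo-3-ethoxy-2-methoxybenzaldehyde F2. Ullmann coupling of F2 with 1 (CuI, N,N-dimethylglycine, Cs2CO3, dioxane, 100 °C) should give 3-ethoxy-2-methoxy-5-(2,4,6-trimethoxyphenoxy)benzaldehyde F3; here the hindered oxygen on carbon 1 of ring A is the nucleophile and the bromide sits between two CH groups. Baeyer–Villiger (Dakin-type) oxidation with mCPBA (NaHCO3, CH2Cl2, 0 °C) should give 3-ethoxy-2-methoxy-5-(2,4,6-trimethoxyphenoxy)phenyl formate F4, and methanolysis (K2CO3, MeOH) gives 16.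

2. Step 9. Oxidative addition of copper to the electron-rich bromide, which has an aryloxy group ortho to it, may be slow. Reduction of the carbon–bromine bond and oxidation of the phenol could then compete. Fallback, setting out from 25 and coming back at 26: the polarity of ring C is inverted. Bromine–lithium exchange on 25 in the presence of B(OiPr)3 (n-BuLi, THF, −78 °C; aqueous HCl) gives {2-[3,5-dimethoxy-4-(3,4,5-trimethoxyphenoxy)phenoxy]-3,4,5-trimethoxyphenyl}boronic acid F5. Chan–Lam–Evans coupling of F5 with 16 (Cu(OAc)2, pyridine, 4 Å MS, O2, CH2Cl2, rt) forms the ether between carbon 5 of ring B and carbon 1 of ring C at room temperature and gives 26.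

3. Step 10. Cleavage of thirteen ethers may stop part-way when partly dealkylated boron aryloxides precipitate. The pyrogallol-type rings may also be oxidised by air during aqueous isolation. Fallback, setting out from 26 and coming back at 27: capture, purify, release. The crude product of the BBr3 cleavage is acetylated without purification (Ac2O, pyridine, DMAP, rt) to 2-(3-{2-[3,5-diacetoxy-4-(3,4,5-triacetoxyphenoxy)phenoxy]-3,4,5-triacetoxyphenoxy}-4,5-diacetoxyphenoxy)benzene-1,3,5-triyl triacetate F6. F6 is stable in air and can be separated on silica from partly alkylated material. Deacetylation (catalytic NaOMe, degassed MeOH, then acidic resin) releases 27 under oxygen-free conditions.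

**Further compounds**

F1 | step 4 | 5-bromo-3-ethoxy-2-hydroxybenzaldehyde (purchased) | CCOc1cc(Br)cc(C=O)c1O
F2 | step 4 | 5-bromo-3-ethoxy-2-methoxybenzaldehyde | CCOc1cc(Br)cc(C=O)c1OC
F3 | step 4 | 3-ethoxy-2-methoxy-5-(2,4,6-trimethoxyphenoxy)benzaldehyde | CCOc1cc(Oc2c(OC)cc(OC)cc2OC)cc(C=O)c1OC
F4 | step 4 | 3-ethoxy-2-methoxy-5-(2,4,6-trimethoxyphenoxy)phenyl formate | CCOc1cc(Oc2c(OC)cc(OC)cc2OC)cc(OC=O)c1OC
F5 | step 9 | {2-[3,5-dimethoxy-4-(3,4,5-trimethoxyphenoxy)phenoxy]-3,4,5-trimethoxyphenyl}boronic acid | COc1cc(B(O)O)c(Oc2cc(OC)c(Oc3cc(OC)c(OC)c(OC)c3)c(OC)c2)c(OC)c1OC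
F6 | step 10 | 2-(3-{2-[3,5-diacetoxy-4-(3,4,5-triacetoxyphenoxy)phenoxy]-3,4,5-triacetoxyphenoxy}-4,5-diacetoxyphenoxy)benzene-1,3,5-triyl triacetate | CC(=O)Oc1cc(OC(C)=O)c(Oc2cc(OC(C)=O)c(OC(C)=O)c(Oc3cc(OC(C)=O)c(OC(C)=O)c(OC(C)=O)c3Oc3cc(OC(C)=O)c(Oc4cc(OC(C)=O)c(OC(C)=O)c(OC(C)=O)c4)c(OC(C)=O)c3)c2)c(OC(C)=O)c1
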